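**Retrosynthetic overview**
1. The target comes from its hepta-O-benzyl ether by hydrogenolysis in the last step.
2. C2 and C3 are set together by one asymmetric syn-hydrogenation of the C2=C3 bond of a flav-2-en-3-yl gallate, the chemical counterpart of anthocyanidin reductase. The gallate is already in place and directs the metal, so no trans-to-cis correction and no late esterification are needed.
3. The flav-2-ene comes from an anthocyanidin-type flavylium 3-O-gallate by hydride delivery to C4 from an NADH-like dihydropyridine.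
4. Ring C comes from acid-mediated chalcone formation and chalcone-to-flavylium closure (phenol oxygen onto the C3 chain) between a ring A salicylaldehyde and a ring B phenacyl gallate.
5. Ring order: rings A, B and the galloyl ring are bought; ring C is the only ring formed (step 5) and receives both stereocentres one step later.

Assumption: methyl 3,5-dihydroxy-4-methoxybenzoate, 3,4,5-tris(benzyloxy)benzoic acid and 2,4,6-trihydroxybenzaldehyde are taken as catalogue chemicals.

**Route**

Step 1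
Reactants: 1 methyl 3,5-dihydroxy-4-methoxybenzoate
Product: 2 methyl 3,5-bis(benzyloxy)-4-methoxybenzoate
Conditions: BnBr (2.3 equiv), K2CO3 (2.5 equiv), DMF, 60 °C
Reagents that add atoms: benzyl bromide, BrCc1ccccc1
Why: Williamson ether synthesis (SN2) on the two equivalent phenols, with the methyl ester and the aryl methyl ether inert to carbonate.

Step 2
Reactants: 2 methyl 3,5-bis(benzyloxy)-4-methoxybenzoate
Product: 4 1-[3,5-bis(benzyloxy)-4-methoxyphenyl]-2-chloroethan-1-one, via lithium hemiketal alkoxide 3 (not isolated)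
Conditions: ClCH2I (1.5 equiv), MeLi·LiBr (1.4 equiv, slow addition), THF/Et2O, −78 °C; AcOH quench at −78 °C
Reagents that add atoms: chloroiodomethane, ClCI
Why: Barbier-type carbenoid homologation of an ester, in which chloromethyllithium (from iodine–lithium exchange) adds once because tetrahedral adduct 3 is stable at −78 °C and collapses to the chloromethyl ketone only on the cold acidic quench.

Step 3
Reactants: 4 1-[3,5-bis(benzyloxy)-4-methoxyphenyl]-2-chloroethan-1-one, 5 3,4,5-tris(benzyloxy)benzoic acid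
Product: 6 2-[3,5-bis(benzyloxy)-4-methoxyphenyl]-2-oxoethyl 3,4,5-tris(benzyloxy)benzoate
Conditions: Cs2CO3 (1.0 equiv), NaI (10 mol %), DMF, rt
Reagents that add atoms: none
Why: SN2 displacement of the activated phenacyl chloride (Finkelstein-assisted) by the cesium carboxylate gives the phenacyl ester and puts the galloyl group in place before any ring or stereocentre exists.

Step 4
Reactants: 7 2,4,6-trihydroxybenzaldehyde
Product: 8 2,4-bis(benzyloxy)-6-hydroxybenzaldehyde
Conditions: BnBr (2.05 equiv), K2CO3 (2.2 equiv), DMF, 0 °C → rt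
Reagents that add atoms: benzyl bromide, BrCc1ccccc1
Why: Williamson ether synthesis that stops after the para and one ortho hydroxyl, because the remaining ortho hydroxyl is held in a chelated hydrogen bond to the formyl group and is far less nucleophilic.

Step 5
Reactants: 6 2-[3,5-bis(benzyloxy)-4-methoxyphenyl]-2-oxoethyl 3,4,5-tris(benzyloxy)benzoate, 8 2,4-bis(benzyloxy)-6-hydroxybenzaldehyde
Product: 11 5,7-bis(benzyloxy)-2-[3,5-bis(benzyloxy)-4-methoxyphenyl]-4H-chromen-3-yl 3,4,5-tris(benzyloxy)benzoate, via 2-hydroxychalcone 9 (not isolated), via flavylium chloride 10 (not isolated)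
Conditions: dry HCl (g), EtOAc, 0 °C → rt, 24 h; evaporate; then Hantzsch ester (diethyl 2,6-dimethyl-1,4-dihydropyridine-3,5-dicarboxylate, 1.2 equiv), CH2Cl2, 0 °C; aq NaHCO3 work-up
Reagents that add atoms: none
Why: Acid-catalysed aldol condensation (Robinson anthocyanidin synthesis) gives chalcone 9, whose phenol closes ring C onto the ketone with loss of water to the aromatic flavylium 10, and the NADH-type dihydropyridine then transfers hydride to the unhindered, most electrophilic C4 to give the neutral flav-2-ene without creating a stereocentre.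

Step 6
Reactants: 11 5,7-bis(benzyloxy)-2-[3,5-bis(benzyloxy)-4-methoxyphenyl]-4H-chromen-3-yl 3,4,5-tris(benzyloxy)benzoate
Product: 12 (2R,3R)-5,7-bis(benzyloxy)-2-[3,5-bis(benzyloxy)-4-methoxyphenyl]-3,4-dihydro-2H-chromen-3-yl 3,4,5-tris(benzyloxy)benzoate
Conditions: [Rh(cod)(Me-DuPhos)]BF4 (5 mol %, the antipode giving (2R,3R)-12), H2 (50 bar), CF3CH2OH/CH2Cl2 1:1, 40 °C
Reagents that add atoms: none
Why: Proposed new method: the gallate carbonyl and the C2=C3 bond chelate the cationic monovalent rhodium centre as enol esters and enamides do, both hydrogens are then delivered to one face (syn addition) so that H-2 and H-3 are cis and the aryl and acyloxy groups end up 2,3-cis, and the C2-symmetric diphosphine selects the face that gives 2R,3R, the closest known reaction types being [Rh(cod)(diphosphine)]BF4-catalysed asymmetric hydrogenation of tetrasubstituted cyclic enamides and enol esters and the asymmetric hydrogenation of 2-aryl-4H-chromenes to flavans.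

Step 7
Reactants: 12 (2R,3R)-5,7-bis(benzyloxy)-2-[3,5-bis(benzyloxy)-4-methoxyphenyl]-3,4-dihydro-2H-chromen-3-yl 3,4,5-tris(benzyloxy)benzoate
Product: 13 4'-O-methylepigallocatechin-3-O-gallate
Conditions: H2 (1 atm), Pd(OH)2/C, THF/MeOH 1:1, rt
Reagents that add atoms: none
Why: Hydrogenolysis of the seven aryl benzyl ethers under neutral conditions at room temperature leaves the aryl methyl ether, the gallate ester and both stereocentres untouched (no acid, base or heat that could epimerise C2).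

**Compound list**
1 | methyl 3,5-dihydroxy-4-methoxybenzoate | COC(=O)c1cc(O)c(OC)c(O)c1 | starting material
2 | methyl 3,5-bis(benzyloxy)-4-methoxybenzoate | COC(=O)c1cc(OCc2ccccc2)c(OC)c(OCc2ccccc2)c1 | intermediate
3 | lithium 1-[3,5-bis(benzyloxy)-4-methoxyphenyl]-2-chloro-1-methoxyethan-1-olate (racemic tetrahedral adduct) | [Li+].[O-]C(OC)(CCl)c1cc(OCc2ccccc2)c(OC)c(OCc2ccccc2)c1 | intermediate
4 | 1-[3,5-bis(benzyloxy)-4-methoxyphenyl]-2-chloroethan-1-one | O=C(CCl)c1cc(OCc2ccccc2)c(OC)c(OCc2ccccc2)c1 | intermediate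
5 | 3,4,5-tris(benzyloxy)benzoic acid | OC(=O)c1cc(OCc2ccccc2)c(OCc2ccccc2)c(OCc2ccccc2)c1 | starting material
6 | 2-[3,5-bis(benzyloxy)-4-methoxyphenyl]-2-oxoethyl 3,4,5-tris(benzyloxy)benzoate | COc1c(OCc2ccccc2)cc(C(=O)COC(=O)c2cc(OCc3ccccc3)c(OCc3ccccc3)c(OCc3ccccc3)c2)cc1OCc1ccccc1 | intermediate
7 | 2,4,6-trihydroxybenzaldehyde | O=Cc1c(O)cc(O)cc1O | starting material
8 | 2,4-bis(benzyloxy)-6-hydroxybenzaldehyde | O=Cc1c(O)cc(OCc2ccccc2)cc1OCc1ccccc1 | intermediate
9 | (E)-3-[2,4-bis(benzyloxy)-6-hydroxyphenyl]-1-[3,5-bis(benzyloxy)-4-methoxyphenyl]-1-oxoprop-2-en-2-yl 3,4,5-tris(benzyloxy)benzoate (2-hydroxychalcone, ring A cis to the aroyl group) | COc1c(OCc2ccccc2)cc(C(=O)/C(OC(=O)c2cc(OCc3ccccc3)c(OCc3ccccc3)c(OCc3ccccc3)c2)=C\c2c(O)cc(OCc3ccccc3)cc2OCc2ccccc2)cc1OCc1ccccc1 | intermediate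
10 | 5,7-bis(benzyloxy)-2-[3,5-bis(benzyloxy)-4-methoxyphenyl]-3-{[3,4,5-tris(benzyloxy)benzoyl]oxy}chromenylium chloride | COc1c(OCc2ccccc2)cc(-c2[o+]c3cc(OCc4ccccc4)cc(OCc4ccccc4)c3cc2OC(=O)c2cc(OCc3ccccc3)c(OCc3ccccc3)c(OCc3ccccc3)c2)cc1OCc1ccccc1.[Cl-] | intermediate
11 | 5,7-bis(benzyloxy)-2-[3,5-bis(benzyloxy)-4-methoxyphenyl]-4H-chromen-3-yl 3,4,5-tris(benzyloxy)benzoate | COc1c(OCc2ccccc2)cc(C2=C(OC(=O)c3cc(OCc4ccccc4)c(OCc4ccccc4)c(OCc4ccccc4)c3)Cc3c(OCc4ccccc4)cc(OCc4ccccc4)cc3O2)cc1OCc1ccccc1 | intermediate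
12 | (2R,3R)-5,7-bis(benzyloxy)-2-[3,5-bis(benzyloxy)-4-methoxyphenyl]-3,4-dihydro-2H-chromen-3-yl 3,4,5-tris(benzyloxy)benzoate (2,3-cis) | COc1c(OCc2ccccc2)cc([C@H]2Oc3cc(OCc4ccccc4)cc(OCc4ccccc4)c3C[C@H]2OC(=O)c2cc(OCc3ccccc3)c(OCc3ccccc3)c(OCc3ccccc3)c2)cc1OCc1ccccc1 | intermediate
13 | 4'-O-methylepigallocatechin-3-O-gallate, (2R,3R)-5,7-dihydroxy-2-(3,5-dihydroxy-4-methoxyphenyl)-3,4-dihydro-2H-chromen-3-yl 3,4,5-trihydroxybenzoate | COc1c(O)cc([C@H]2Oc3cc(O)cc(O)c3C[C@H]2OC(=O)c2cc(O)c(O)c(O)c2)cc1O | target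

**Step count:** 7 steps in total. The longest linear sequence is 6 steps (steps 1, 2, 3, 5, 6, 7); step 4 is a one-step side branch.

**Steps most likely to fail and their fallbacks**

Step 6 carries the most risk. The alkene is tetrasubstituted and flanked by large groups, and the catalyst may isomerise it to the flav-3-ene or cleave the enol C–O bond. The hand of the ligand that gives 2R,3R is not predictable for this new substrate class. It has to be fixed in the first run by chiral HPLC.

The fallback sets out from 11 and returns at 12. It replaces alkene hydrogenation by a ketone reduction with dynamic kinetic resolution, which is the tautomer logic of the enzymatic reduction.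
- Mild methanolysis of the enol ester (K2CO3 cat., MeOH/THF, 0 °C, under argon) gives rac-5,7-bis(benzyloxy)-2-[3,5-bis(benzyloxy)-4-methoxyphenyl]chroman-3-one F1.
- Its C2 centre is benzylic, alpha to the ketone and epimerises under base. Hydrogenation with RuCl2[(R)-Xyl-SDP][(S,S)-DPEN] and KOt-Bu (H2 50 bar, i-PrOH/toluene) reduces the faster-reacting enantiomer while the other racemises, as with racemic 2-arylcycloalkanones. The catalyst enantiomer is chosen to give the 2,3-cis alcohol (2R,3R)-5,7-bis(benzyloxy)-2-[3,5-bis(benzyloxy)-4-methoxyphenyl]chroman-3-ol F2.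
- Steglich esterification of F2 with acid 5 (DCC, DMAP, CH2Cl2) gives 12.

Step 5 is the second risk. Saturated HCl may slowly cleave or migrate the benzyl groups on the phloroglucinol ring. The 3-acyloxyflavylium 10 is an activated ester that adds water at C2. Some hydride may go to C2 and give the flav-3-ene isomer.

The fallback sets out from 8 and 6 and returns at 11. It never passes through a flavylium, so C4 is a CH2 group from the start.
- NaBH4 (MeOH/THF, 0 °C) reduces 8 to 3,5-bis(benzyloxy)-2-(hydroxymethyl)phenol F3.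
- TMSOTf/Et3N (CH2Cl2, 0 °C) converts 6 into (Z)-2-[3,5-bis(benzyloxy)-4-methoxyphenyl]-2-[(trimethylsilyl)oxy]ethenyl 3,4,5-tris(benzyloxy)benzoate F4.
- Sc(OTf)3 (5 mol %, CH2Cl2, −20 °C) ionises the electron-rich benzylic alcohol F3 in the presence of F4 (Mukaiyama-type benzylation). This gives racemic 3-[2,4-bis(benzyloxy)-6-hydroxyphenyl]-1-[3,5-bis(benzyloxy)-4-methoxyphenyl]-1-oxopropan-2-yl 3,4,5-tris(benzyloxy)benzoate F5.
- The phenol of F5 adds to the ketone, and dehydration (TsOH cat., toluene, 4 Å sieves, 40 °C) gives 11.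

Step 2 is the third risk. Adduct 3 may collapse early, which leads to double addition and epoxide formation, and the carbenoid decomposes above −78 °C.

The fallback sets out from 2 and returns at 6, bypassing 3 and 4.
- Acylation of dimethylsulfoxonium methylide by ester 2 (Me3S(O)I, KOt-Bu, THF, reflux) gives the bench-stable 1-[3,5-bis(benzyloxy)-4-methoxyphenyl]-2-[dimethyl(oxo)-λ6-sulfanylidene]ethan-1-one F6.
- O–H insertion of acid 5 with [Ir(cod)Cl]2 (2 mol %, 1,2-dichloroethane, 70 °C) gives 6. Mechanistically this is protonation of the ylide carbon by the acid and displacement of dimethyl sulfoxide by the carboxylate.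

**Further compounds**
F1 | step 6 | rac-5,7-bis(benzyloxy)-2-[3,5-bis(benzyloxy)-4-methoxyphenyl]chroman-3-one | COc1c(OCc2ccccc2)cc(C2Oc3cc(OCc4ccccc4)cc(OCc4ccccc4)c3CC2=O)cc1OCc1ccccc1
F2 | step 6 | (2R,3R)-5,7-bis(benzyloxy)-2-[3,5-bis(benzyloxy)-4-methoxyphenyl]chroman-3-ol | COc1c(OCc2ccccc2)cc([C@H]2Oc3cc(OCc4ccccc4)cc(OCc4ccccc4)c3C[C@H]2O)cc1OCc1ccccc1
F3 | step 5 | 3,5-bis(benzyloxy)-2-(hydroxymethyl)phenol | OCc1c(O)cc(OCc2ccccc2)cc1OCc1ccccc1
F4 | step 5 | (Z)-2-[3,5-bis(benzyloxy)-4-methoxyphenyl]-2-[(trimethylsilyl)oxy]ethenyl 3,4,5-tris(benzyloxy)benzoate | COc1c(OCc2ccccc2)cc(/C(O[Si](C)(C)C)=C/OC(=O)c2cc(OCc3ccccc3)c(OCc3ccccc3)c(OCc3ccccc3)c2)cc1OCc1ccccc1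
F5 | step 5 | rac-3-[2,4-bis(benzyloxy)-6-hydroxyphenyl]-1-[3,5-bis(benzyloxy)-4-methoxyphenyl]-1-oxopropan-2-yl 3,4,5-tris(benzyloxy)benzoate | COc1c(OCc2ccccc2)cc(C(=O)C(Cc2c(O)cc(OCc3ccccc3)cc2OCc2ccccc2)OC(=O)c2cc(OCc3ccccc3)c(OCc3ccccc3)c(OCc3ccccc3)c2)cc1OCc1ccccc1
F6 | step 2 | 1-[3,5-bis(benzyloxy)-4-methoxyphenyl]-2-[dimethyl(oxo)-λ6-sulfanylidene]ethan-1-one | COc1c(OCc2ccccc2)cc(C(=O)C=S(C)(C)=O)cc1OCc1ccccc1
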